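## Structural features

The molecule consists of three carbocycles. Ring A is an enolised 2-acylcyclohexane-1,3,5-trione with the 3-methylbutanoyl group on one carbon and two prenyl groups on the carbon opposite. Ring B is a cyclohexane that shares the spiro carbon Cs with ring A. Ring C is a cyclopentane trans-fused to ring B along Ca–Cb. Ring B runs Cs–B1–Ca–Cb–Cd–B2 (B1 and B2 are CH2). Ca carries the ring C carbinol carbon Cc (CH3, OH) and Cb carries the ring B carbinol Cd (CH3, OH), so Cc, Ca, Cb and Cd are four contiguous stereocentres, and Cs, one methylene away on either side, is the fifth. Cs is stereogenic only because its two ring A carbonyl neighbours differ: Cax is bonded to the diprenyl carbon and Ceq to the acyl-bearing carbon. The trans fusion locks the chair of ring B; in it the Cd hydroxyl is axial (its methyl equatorial), Cax is axial on the same face and 1,3 to that hydroxyl, and the hydrogen on Ca is the third axial group on that face. The fragile groups are the β-triketone (acidic, ambident towards alkylation, with a non-enolisable carbonyl between two quaternary carbons that nucleophiles can cleave), the two tertiary alcohols (they ionise in acid) and the two trisubstituted alkenes (they survive neither oxidants nor strong acid), so the prenyl groups must come after any oxidation. The real difficulty is Cs, that is, distinguishing two carbonyl carbons on a centre insulated from the other stereocentres by B1 and B2, together with the axial tertiary C–O bond on Cd. The key step uses the fact that the Cd oxygen, Cd, B2, Cs and Cax are the five atoms of a γ-lactone: an axial carboxyl on Cs can deliver oxygen to the axial Cd–H bond, which makes the carbinol and marks that carboxyl as Cax in one act.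

## Logic of the disconnections

From 18 the two C–C bonds between the ring A methylene carbon and the prenyl groups are cut, which gives 16 and two equivalents of 17. The gem-diprenyl carbon between two carbonyls is the classical product of enolate alkylation, and cutting here removes both acid-sensitive alkenes from all earlier steps. The forward step must alkylate carbon and not oxygen, twice at the same carbon, and must leave two free tertiary alcohols alone.

16 is opened at the ring A bond between that methylene carbon and Cax. In this direction the axial Cd hydroxyl and Cax, which are 1,3-diaxial in 16, merge into one functional group, the γ-lactone of 15, and the methylene becomes the methyl of an acetyl group. The gain is that ring A disappears and the Cs problem is reduced to "which carboxyl is the lactone". The forward Claisen closure must deprotonate the acetyl CH3 and not the 3-methylbutanoyl CH2, and must not shed an acyl group.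

15 is cut between Ceq and the central carbon of the triacylmethane, which gives 10 and 11. C-acylation of a 1,3-diketone by an acid chloride is a dependable way to a triacylmethane, and 11 brings in the complete acyl side chain and two ring A carbons. The forward step must activate the free acid of 10 in the presence of a tertiary alcohol and a lactone, and must acylate carbon.

10 is cut at the Cd–O bond, the only bond the key step forms, which leads to 9. This removes the Cs stereocentre (9 has two carboxyls on Cs) and the Cd oxygen, and leaves a hydrocarbon ring B with every large group equatorial. The forward step must oxidise the axial Cd–H with retention and prefer it to the equally syn-axial Ca–H.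

9 is taken back to 8 by ester hydrolysis, and 8 is cut at Cs–B2, which gives 7. A malonyl radical closing 6-endo on the isopropenyl group forms ring B on a preset trans-1,2-disubstituted cyclopentane, so the trans fusion is inherited. The forward step must close 6-endo and deliver hydrogen to the axial face of the Cd radical.

7 is simplified to 6 by removing bromine, and 6 is cut at the Cc–CH3 bond, which gives 5. A methyl nucleophile adding to the cyclopentanone sets Cc. The forward step must attack the face opposite the adjacent side chain and leave the malonate esters intact.

5 is cut at Cb–Cd and Ca–B1, which gives 1, 2 and 3 by way of 4. Conjugate addition with enolate trapping makes both bonds in one operation from three purchasable reagents. The forward step must set Cb with enantiocontrol; the trans relation of Ca follows from anti approach and is also the thermodynamic one.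

## Other disconnections considered

Alternative 1: The cut removes the fusion bond Ca–Cb together with the ring C bond P1–P2 (sulfonyl carbon to its neighbouring CH2), so rings B and C fall apart together into the acyclic malonate A1. A1 carries a 2-(trimethylsilylmethyl)allyl carbonate on the B1 arm and an (E)-vinyl sulfone behind the silyl-protected Cd carbinol on the B2 arm. In the forward sense zerovalent palladium (from Pd(OAc)2 and P(OiPr)3) would ionise the carbonate, and the trimethylenemethane complex would add to the vinyl sulfone, first at Cb and then by closure at the sulfonyl carbon, to give the bicyclic diester A2.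
- In its favour: two rings and two C–C bonds in one catalytic step. The Cd oxygen is present from the start, so no C–H oxidation and no site-selectivity question arises; on this point it is better than the chosen plan. The cycloaddition is also better precedented than a directed oxidation with two competing methines.
- Against it here: A1 is a long linear target in itself (enantioenriched tertiary carbinol, vinyl sulfone, unsymmetrical double alkylation of a malonate). Intramolecular cycloadditions of this kind do not reliably give the trans ring fusion. A2 still needs desulfonylation and a face-selective conversion of the exocyclic methylene into the ring C carbinol, which nothing in A2 controls.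
- Comparison: on Cs the two plans are equal, because after desilylation the Cd hydroxyl of A2 would lactonise onto the syn-axial ester by the same geometric differentiation. The step count would be clearly higher, and two stereocentres (the fusion and Cc) would be less secure than in the chosen plan.

Alternative 2: Here the weight is put on the first C–C bond-forming event. Cb–Cd and Ca–B1 are cut, and copper-catalysed asymmetric addition of 2 to 1 with trapping of the magnesium enolate by 3 would give the trans-2,3-disubstituted cyclopentanone A3.
- In its favour: two bonds, two stereocentres (Cb from the catalyst, Ca from anti approach and thermodynamics) and all carbons of rings B and C except two methyl groups, in one operation. As precedent it is the stronger step. In step economy it is the equal of the chosen plan, because A3 is identical with 5 and the reaction is step 1 of the route.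
- Against making it the centre of the plan: it settles only the easier part. Cs, the Cd oxygen and all of ring A remain open after it, and without the lactone device the two esters would have to be distinguished some other way. Its own weak points are the enantioselectivity with an α-branched alkenyl Grignard reagent on cyclopentenone and the tendency of 3 to oligomerise.
- Comparison: the two are not rivals. The chosen plan contains this disconnection and adds the step that solves Cs and Cd.

Alternative 3: The cut is Cs–B2. The aromatic acylphloroglucinol A4 carries, on the ring carbon that becomes Cs, the B1–cyclopentane arm with a 2-methyloxirane on Cb. Its phenoxide, held to the epoxide oxygen by a chelating cation, would attack the epoxide CH2 through the ipso carbon, close ring B, dearomatise ring A and free the Cd hydroxyl, giving A5.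
- In its favour: ring A is bought as an arene and needs no Claisen construction, the Cd oxygen comes from an epoxide, and the route is convergent. On step economy and convergence it is better than the chosen plan. A5 is identical with 16, so the end game is equal.
- Against it here: alkylation of a phloroglucinol at an already substituted carbon by an unactivated primary epoxide carbon is thinly precedented (this class normally uses allylic or benzylic electrophiles), and phenoxide O-alkylation between molecules competes. Two stereochemical elements are weakly controlled: the epoxide configuration, which becomes Cd, and the rotamer of the arene in the closure, which decides whether Cax or Ceq ends up syn to the Cd oxygen, since both ortho oxygens can chelate.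
- Comparison: in the chosen plan both of those elements follow from the locked chair of ring B. The alternative is shorter, but its stereochemistry is less determined.

Key step: step 6

Assumptions (remarks on the chemistry):
- The ligand enantiomer in step 1 is chosen to give (S) at the isopropenyl-bearing carbon; the sense is checked in a first run.
- 14 and 15 are drawn as triketo tautomers (their central carbon is enolised and is not a defined stereocentre); 16 and 18 are drawn as the enol tautomer of the target.

## Route

Step 1
Reactants: 1 cyclopent-2-en-1-one; 2 isopropenylmagnesium bromide; 3 diethyl methylenemalonate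
Product: 5 diethyl 2-{[(1R,5S)-2-oxo-5-(prop-1-en-2-yl)cyclopentyl]methyl}propanedioate, via magnesium enolate 4 (not isolated)
Conditions: CuBr·SMe2 (5 mol %), 1-[2-(diphenylphosphino)ferrocenyl]ethyldicyclohexylphosphine (6 mol %; Josiphos, its enantiomer chosen for (S)-4), tBuOMe, −78 °C; then 3 (1.05 equiv, slow addition), THF, −78 °C; aq. NH4Cl
Reagents that add atoms: none
Why: Copper-catalysed asymmetric conjugate addition of a Grignard reagent followed by Michael trapping of the magnesium enolate 4 by the very electrophilic 3 (three-component coupling); the ferrocenyl diphosphine–copper complex should set the isopropenyl-bearing carbon (S), and the malonate arm enters anti to it, the 2,3-trans ketone also being the thermodynamic epimer.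

Step 2
Reactants: 5 diethyl 2-{[(1R,5S)-2-oxo-5-(prop-1-en-2-yl)cyclopentyl]methyl}propanedioate
Product: 6 diethyl 2-{[(1R,2S,5S)-2-hydroxy-2-methyl-5-(prop-1-en-2-yl)cyclopentyl]methyl}propanedioate
Conditions: MeMgBr (2.5 equiv), CeCl3 (2.5 equiv), THF, −78 °C; aq. NH4Cl, −78 °C → rt
Reagents that add atoms: methylmagnesium bromide, C[Mg]Br
Why: Organocerium 1,2-addition; the first equivalent turns the malonate into its enolate, which shields both esters, and the weakly basic reagent should attack the ketone from the face opposite the adjacent side chain, so the new hydroxyl is cis to that chain and the methyl trans to it (Cc as in the target), any minor epimer being removed by chromatography.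

Step 3
Reactants: 6 diethyl 2-{[(1R,2S,5S)-2-hydroxy-2-methyl-5-(prop-1-en-2-yl)cyclopentyl]methyl}propanedioate
Product: 7 diethyl 2-bromo-2-{[(1R,2S,5S)-2-hydroxy-2-methyl-5-(prop-1-en-2-yl)cyclopentyl]methyl}propanedioate
Conditions: NaH (1.05 equiv), THF, 0 °C; NBS (1.1 equiv), 0 °C
Reagents that add atoms: N-bromosuccinimide, O=C1CCC(=O)N1Br
Why: Electrophilic bromination of a malonate enolate; one equivalent of NaH removes only the malonate proton, which is far more acidic than the tertiary hydroxyl, and the enolate should react with NBS faster than the alkene does.

Step 4
Reactants: 7 diethyl 2-bromo-2-{[(1R,2S,5S)-2-hydroxy-2-methyl-5-(prop-1-en-2-yl)cyclopentyl]methyl}propanedioate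
Product: 8 diethyl (3S,3aR,7S,7aR)-3-hydroxy-3,7-dimethyloctahydro-1H-indene-5,5-dicarboxylate
Conditions: Bu3SnH (1.3 equiv, syringe pump), AIBN (0.2 equiv), PhH (0.01 M), 80 °C
Reagents that add atoms: none
Why: Tin hydride chain reduction in which the electrophilic malonyl radical adds 6-endo-trig to the CH2 terminus of the 1,1-disubstituted alkene through a chair (5-exo closure would give a strained trans-fused bicyclo[3.3.0]octane), so the trans-hydrindane forms; the tertiary Cd radical should take hydrogen on its axial lobe (torsional preference of cyclohexyl radicals, and the methyl avoids a developing syn-axial clash with the axial ester), which leaves the methyl equatorial and the new C–H axial and syn to the axial ester.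

Step 5
Reactants: 8 diethyl (3S,3aR,7S,7aR)-3-hydroxy-3,7-dimethyloctahydro-1H-indene-5,5-dicarboxylate
Product: 9 (3S,3aR,7S,7aR)-3-hydroxy-3,7-dimethyloctahydro-1H-indene-5,5-dicarboxylic acid
Conditions: KOH (10 equiv), EtOH/H2O 3:1, 80 °C; 1 M HCl, 0 °C
Reagents that add atoms: potassium hydroxide, [K+].[OH-]
Why: Saponification of a geminal diester with excess hydroxide; the dicarboxylate does not decarboxylate in base, the dialkylmalonic acid is stable when set free cold, and no stereocentre is touched.

Step 6
Reactants: 9 (3S,3aR,7S,7aR)-3-hydroxy-3,7-dimethyloctahydro-1H-indene-5,5-dicarboxylic acid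
Product: 10 (1R,2S,5S,6R,8R)-5-hydroxy-1,5-dimethyl-9-oxo-10-oxatricyclo[6.2.1.0(2,6)]undecane-8-carboxylic acid
Conditions: [Fe(PDP)(CH3CN)2](SbF6)2 (3 × 5 mol %; PDP = 1,1'-bis(pyridin-2-ylmethyl)-2,2'-bipyrrolidine, the enantiomer matched to 9), 50% aq. H2O2 (3 × 1.2 equiv), CH3CN, rt, portionwise, no added acid
Reagents that add atoms: none
Why: This is a carboxylic acid-directed γ-C–H lactonisation by a non-heme iron catalyst, the closest known reaction type being the iron–PDP/H2O2 oxidation of tertiary γ-C–H bonds of aliphatic acids to γ-lactones. A carboxyl group of 9 binds iron as a carboxylate ligand, assists heterolysis of the bound peroxide and gives an iron–oxo carboxylate (formally pentavalent iron). Only the axial carboxyl can bring the oxo group to a C–H bond, because it is 1,3-diaxial to the hydrogens on Cd and Ca, whereas the equatorial carboxyl points away from every tertiary hydrogen. Hydrogen abstraction from Cd–H and rebound of the carboxylate oxygen form the Cd–O bond (hydroxyl rebound followed by spontaneous lactonisation of the syn-axial hydroxy acid would give the same product). The ring closed is the five-membered lactone Cax–O–Cd–B2–Cs, formed by O–C bonding across the 1,3-diaxial positions of ring B; it is a 6-oxabicyclo[3.2.1]octan-7-one and can exist only as the cis-diaxial bridge. Cd keeps its configuration because rebound is faster than inversion of the short-lived radical and only the axial face can be bridged; Cs becomes stereogenic and its configuration is set by the locked chair, that is by Ca and Cb, since the carboxyl on the Cd–H face becomes the lactone carbonyl Cax and the other stays as the free acid Ceq. The selectivity needed is Cd–H over the equally syn-axial Ca–H: Ca–H lies β to the electron-withdrawing ring C hydroxyl, sits next to the fully substituted Cc and belongs to the ring fusion, while Cd–H is on an unhindered, methyl-bearing and more electron-rich carbon. The tertiary alcohol has no α-hydrogen, and the directed mode should keep all other C–H bonds out of reach.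

Step 7
Reactants: 10 (1R,2S,5S,6R,8R)-5-hydroxy-1,5-dimethyl-9-oxo-10-oxatricyclo[6.2.1.0(2,6)]undecane-8-carboxylic acid; 11 6-methylheptane-2,4-dione
Product: 15 (1R,2S,5S,6R,8R)-8-(2-acetyl-5-methyl-3-oxohexanoyl)-5-hydroxy-1,5-dimethyl-10-oxatricyclo[6.2.1.0(2,6)]undecan-9-one, via bis(trimethylsilyl) derivative 12 (not isolated), via silyl ether acid chloride 13 (not isolated), via silylated triketone 14 (not isolated)
Conditions: (Me3Si)2NH (3 equiv), Me3SiOTf (2 mol %), CH2Cl2, rt, evaporate; (COCl)2 (1.2 equiv), DMF (cat.), CH2Cl2, 0 °C → rt, evaporate; 11 (1.2 equiv), MgCl2 (1.2 equiv), pyridine (2.5 equiv), CH2Cl2, 0 °C → rt; 1 M HCl, THF, rt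
Reagents that add atoms: none
Why: Transient silylation masks the tertiary hydroxyl and turns the acid into a silyl ester, which oxalyl chloride with catalytic DMF converts into the acid chloride under neutral conditions (it has no α-hydrogen and cannot form a ketene); the magnesium chelate of 11 is then C-acylated at its central carbon (soft enolisation), and dilute acid frees the triacylmethane and cleaves the labile tertiary silyl ether, with no stereocentre changed.

Step 8
Reactants: 15 (1R,2S,5S,6R,8R)-8-(2-acetyl-5-methyl-3-oxohexanoyl)-5-hydroxy-1,5-dimethyl-10-oxatricyclo[6.2.1.0(2,6)]undecan-9-one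
Product: 16 des-prenyl spiro trione (ring A: 5-hydroxy-4-(3-methylbutanoyl)cyclohex-4-ene-1,3-dione spiro-fused at C2 to C5' of (3'S,3a'R,7'R,7a'S)-3',7'-dihydroxy-3',7'-dimethyloctahydroindene; the ring A carbonyl next to the CH2 is axial on ring B and syn to the 7'-hydroxyl)
Conditions: LDA (3.5 equiv), THF, −78 → 0 °C; 1 M HCl, 0 °C
Reagents that add atoms: none
Why: Claisen (Dieckmann-type) cyclisation of a polyanion: LDA removes the enol and hydroxyl protons and then, kinetically, a proton of the acetyl CH3 and not of the β-branched 3-methylbutanoyl CH2; the terminal carbanion attacks the lactone carbonyl (6-exo-trig), the Cd alkoxide leaves, and immediate deprotonation of the new ring CH2 should make the closure irreversible, while Cs keeps all four bonds so that the former lactone carbonyl is Cax by construction.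

Step 9
Reactants: 16 des-prenyl spiro trione; 17 prenyl bromide (1-bromo-3-methylbut-2-ene)
Product: 18 target CNP0198642.4 (16 carrying two 3-methylbut-2-enyl groups on the ring A carbon between Cax and the enol carbon)
Conditions: 17 (2.4 equiv), NaOMe (3.5 equiv), MeOH, 0 °C → rt; dilute citric acid
Reagents that add atoms: none
Why: Double C-alkylation of the dianion of a cyclic β-polyketone, the classical gem-diprenylation of acylphloroglucinol-derived triones; in methanol the more basic carbon between Cax and the enol carbon should be alkylated twice by the soft allylic bromide, the acyl-bearing carbon and the tertiary hydroxyls do not compete, and no stereocentre is formed or touched.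

## Compound list

1 | cyclopent-2-en-1-one | O=C1C=CCC1 | starting material
2 | isopropenylmagnesium bromide | CC(=C)[Mg]Br | starting material
3 | diethyl methylenemalonate | C=C(C(=O)OCC)C(=O)OCC | starting material
4 | bromomagnesium (S)-3-(prop-1-en-2-yl)cyclopent-1-en-1-olate | C=C(C)[C@H]1CCC(O[Mg]Br)=C1 | intermediate (not isolated)
5 | diethyl 2-{[(1R,5S)-2-oxo-5-(prop-1-en-2-yl)cyclopentyl]methyl}propanedioate | CCOC(=O)C(C[C@@H]1[C@H](CCC1=O)C(C)=C)C(=O)OCC | intermediate
6 | diethyl 2-{[(1R,2S,5S)-2-hydroxy-2-methyl-5-(prop-1-en-2-yl)cyclopentyl]methyl}propanedioate | CCOC(=O)C(C[C@@H]1[C@H](CC[C@]1(C)O)C(C)=C)C(=O)OCC | intermediate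
7 | diethyl 2-bromo-2-{[(1R,2S,5S)-2-hydroxy-2-methyl-5-(prop-1-en-2-yl)cyclopentyl]methyl}propanedioate | CCOC(=O)C(Br)(C[C@@H]1[C@H](CC[C@]1(C)O)C(C)=C)C(=O)OCC | intermediate
8 | diethyl (3S,3aR,7S,7aR)-3-hydroxy-3,7-dimethyloctahydro-1H-indene-5,5-dicarboxylate | CCOC(=O)C1(C[C@@H]2[C@H](CC[C@]2(C)O)[C@@H](C)C1)C(=O)OCC | intermediate
9 | (3S,3aR,7S,7aR)-3-hydroxy-3,7-dimethyloctahydro-1H-indene-5,5-dicarboxylic acid (trans-hydrindane malonic acid) | OC(=O)C1(C[C@@H]2[C@H](CC[C@]2(C)O)[C@@H](C)C1)C(=O)O | intermediate
10 | (1R,2S,5S,6R,8R)-5-hydroxy-1,5-dimethyl-9-oxo-10-oxatricyclo[6.2.1.0(2,6)]undecane-8-carboxylic acid (bridged lactone acid) | O=C1[C@@]2(C[C@@H]3[C@H](CC[C@]3(C)O)[C@](C)(O1)C2)C(=O)O | intermediate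
11 | 6-methylheptane-2,4-dione | CC(C)CC(=O)CC(C)=O | starting material
12 | trimethylsilyl ester of 10 with the tertiary hydroxyl as trimethylsilyl ether | O=C1[C@@]2(C[C@@H]3[C@H](CC[C@]3(C)O[Si](C)(C)C)[C@](C)(O1)C2)C(=O)O[Si](C)(C)C | intermediate (not isolated)
13 | acid chloride of 10 with the tertiary hydroxyl as trimethylsilyl ether | O=C1[C@@]2(C[C@@H]3[C@H](CC[C@]3(C)O[Si](C)(C)C)[C@](C)(O1)C2)C(Cl)=O | intermediate (not isolated)
14 | trimethylsilyl ether of 15 | O=C1[C@@]2(C[C@@H]3[C@H](CC[C@]3(C)O[Si](C)(C)C)[C@](C)(O1)C2)C(=O)C(C(C)=O)C(=O)CC(C)C | intermediate (not isolated)
15 | (1R,2S,5S,6R,8R)-8-(2-acetyl-5-methyl-3-oxohexanoyl)-5-hydroxy-1,5-dimethyl-10-oxatricyclo[6.2.1.0(2,6)]undecan-9-one | O=C1[C@@]2(C[C@@H]3[C@H](CC[C@]3(C)O)[C@](C)(O1)C2)C(=O)C(C(C)=O)C(=O)CC(C)C | intermediate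
16 | des-prenyl spiro trione (as described in step 8) | C1C(=O)[C@@]2(C[C@@H]3[C@H](CC[C@]3(C)O)[C@](C)(O)C2)C(=O)C(C(=O)CC(C)C)=C1O | intermediate
17 | prenyl bromide (1-bromo-3-methylbut-2-ene) | CC(C)=CCBr | starting material
18 | CNP0198642.4 | CC(C)=CCC1(CC=C(C)C)C(=O)[C@@]2(C[C@@H]3[C@H](CC[C@]3(C)O)[C@](C)(O)C2)C(=O)C(C(=O)CC(C)C)=C1O | target

## Step count and least certain steps

Total step count: 9. Longest linear sequence: 9 steps (1 to 18); 2, 3, 11 and 17 are bought.

Step 6 (key step). The most likely failure is misdirected hydrogen abstraction, at the fusion methine on Ca, which is placed exactly like Cd–H relative to the axial carboxylate; the catalyst may also be slowed if both carboxyl groups bind one iron centre. The first variable is the choice of ligand enantiomer.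
Fallback: it sets out from 6 and makes the same C–O bond from the alkene stage. Mn(OAc)3·2H2O (2.2 equiv) in AcOH at 70 °C oxidises the malonate to the malonyl radical (trivalent manganese as one-electron oxidant), the same 6-endo closure follows, and the tertiary Cd radical is oxidised to the cation. The syn-axial ester captures the cation with loss of its ethyl group, giving the lactone ethyl ester F1. LiOH in aqueous THF and then acid to pH 2 (a lactone opened on the way recloses from the syn-axial hydroxy acid) comes back to the route at 10. The two carboxyls are told apart by the same geometry, at the price of giving up the late C–H oxidation.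

Step 1. The most likely failure is weak enantiofacial control, because an α-branched alkenyl Grignard reagent on the small, flat cyclopentenone is a demanding case for copper–diphosphine catalysts; oligomerisation of 3 by the enolate is the second concern.
Fallback: it sets out from 2 and 3 and replaces 1 by the auxiliary-bearing enone (R)-2-(4-methylbenzenesulfinyl)cyclopent-2-en-1-one F2. F2 is precomplexed with ZnBr2 in THF at −78 °C and treated with 2; in the zinc chelate of the carbonyl and sulfinyl oxygens the aryl group blocks one face, and by this chelate model the (R)-sulfoxide should give (R) at the β-carbon (the antipode is taken if the sense proves opposite). The stabilised β-keto sulfoxide enolate is then alkylated in the same flask by 3 to give the sulfinyl keto malonate F3. Aluminium amalgam in wet THF cleaves the C–S bond, and protonation (DBU if needed) gives the trans ketone, coming back at 5.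

Step 4. The most likely failure is hydrogen transfer to the equatorial face of the Cd radical, because the axial ester on Cs hinders the axial approach of the bulky stannane; this would place the methyl axial and leave no C–H bond for step 6.
Fallback: it sets out from 7 and avoids hydrogen transfer altogether. Atom-transfer cyclisation (Ru(bpy)3Cl2 1 mol %, LiBr, DMF, blue light) gives the tertiary bromide F4, in which the configuration at Cd does not matter. On warming in CH3CN the bromide ionises with participation of the syn-axial ester and loses bromoethane to give the lactone ethyl ester F1. LiOH and then acid comes back at 10, bypassing 8, 9 and step 6.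

Step 8. The most likely failure is incomplete or misdirected third deprotonation of the crowded triacylmethane (the 3-methylbutanoyl CH2 instead of the acetyl CH3), or loss of an acyl group from it under the amide base.
Fallback: it sets out from 10 and 11 and makes the carbanion on the simple diketone, where the terminal methyl is the established site. The dianion of 11 (LDA, 2.1 equiv, THF, −78 → 0 °C) is added to the dilithium salt of 10 (LiHMDS, 2 equiv); only the lactone carbonyl is electrophilic, and its opening gives the triketo acid F5, which is kept cold because it is a β-keto acid. 1,1'-Carbonyldiimidazole, then DBU with catalytic DMAP, closes ring A by intramolecular C-acylation of the carbon between the two diketone carbonyls (any O-acyl isomer is moved to carbon by DMAP), coming back at 16.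

Step 9. The most likely failure is alkylation on oxygen or incomplete second alkylation, together with methoxide cleavage of the non-enolisable carbonyl once the quaternary carbon is in place.
Fallback: it sets out from 16. Allyl methyl carbonate (2.5 equiv) with Pd(PPh3)4 (5 mol %) in THF alkylates the soft carbon nucleophile twice through the π-allyl complex of divalent palladium, without added base, to give the diallyl trione F6. Cross-metathesis with 2-methylbut-2-ene (excess) and the second-generation Grubbs catalyst (5 mol %) in CH2Cl2 at 40 °C converts both allyl groups into prenyl groups, coming back at 18.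

## Further compounds

F1 | step 6 | ethyl (1R,2S,5S,6R,8R)-5-hydroxy-1,5-dimethyl-9-oxo-10-oxatricyclo[6.2.1.0(2,6)]undecane-8-carboxylate (lactone ethyl ester) | O=C1[C@@]2(C[C@@H]3[C@H](CC[C@]3(C)O)[C@](C)(O1)C2)C(=O)OCC
F2 | step 1 | (R)-2-(4-methylbenzenesulfinyl)cyclopent-2-en-1-one | O=C1CCC=C1[S@](=O)c1ccc(C)cc1
F3 | step 1 | sulfinyl keto malonate (5 carrying the (R)-4-methylbenzenesulfinyl group on the ring carbon that bears the malonate arm; that carbon as a mixture of epimers) | CCOC(=O)C(CC1([S@](=O)c2ccc(C)cc2)[C@H](CCC1=O)C(C)=C)C(=O)OCC
F4 | step 4 | diethyl (3S,3aR,7aS)-7-bromo-3-hydroxy-3,7-dimethyloctahydro-1H-indene-5,5-dicarboxylate (C7 epimers) | CCOC(=O)C1(C[C@@H]2[C@H](CC[C@]2(C)O)C(C)(Br)C1)C(=O)OCC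
F5 | step 8 | triketo acid (ring B carboxylic acid on Cs with Cax as the first carbonyl of a 7-methyl-1,3,5-trioxooctyl chain; free Cd hydroxyl) | OC(=O)[C@]1(C[C@@H]2[C@H](CC[C@]2(C)O)[C@](C)(O)C1)C(=O)CC(=O)CC(=O)CC(C)C
F6 | step 9 | diallyl trione (18 with two prop-2-enyl groups in place of the prenyl groups) | C=CCC1(CC=C)C(=O)[C@@]2(C[C@@H]3[C@H](CC[C@]3(C)O)[C@](C)(O)C2)C(=O)C(C(=O)CC(C)C)=C1O
A1 | alternative 1 | dimethyl 2-{2-[(methoxycarbonyl)oxy]-3-[(trimethylsilyl)methyl]but-3-en-1-yl}-2-{(2R,3E)-4-(benzenesulfonyl)-2-methyl-2-[(triethylsilyl)oxy]but-3-en-1-yl}propanedioate | COC(=O)C(CC(OC(=O)OC)C(=C)C[Si](C)(C)C)(C[C@@](C)(O[Si](CC)(CC)CC)/C=C/S(=O)(=O)c1ccccc1)C(=O)OC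
A2 | alternative 1 | dimethyl 1-(benzenesulfonyl)-7-methyl-3-methylidene-7-[(triethylsilyl)oxy]octahydro-1H-indene-5,5-dicarboxylate (trans-fused, C1 epimers) | COC(=O)C1(C[C@@H]2[C@H](C(S(=O)(=O)c3ccccc3)CC2=C)[C@](C)(O[Si](CC)(CC)CC)C1)C(=O)OC
A3 | alternative 2 | diethyl 2-{[(1R,5S)-2-oxo-5-(prop-1-en-2-yl)cyclopentyl]methyl}propanedioate (identical with 5) | CCOC(=O)C(C[C@@H]1[C@H](CCC1=O)C(C)=C)C(=O)OCC
A4 | alternative 3 | 1-{2,4,6-trihydroxy-3-[((1R,2S,5S)-2-hydroxy-2-methyl-5-(2-methyloxiran-2-yl)cyclopentyl)methyl]phenyl}-3-methylbutan-1-one (epoxide configured to give the Cd carbinol of the target) | CC(C)CC(=O)c1c(O)cc(O)c(C[C@@H]2[C@H](CC[C@]2(C)O)[C@@]3(C)CO3)c1O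
A5 | alternative 3 | des-prenyl spiro trione (identical with 16) | C1C(=O)[C@@]2(C[C@@H]3[C@H](CC[C@]3(C)O)[C@](C)(O)C2)C(=O)C(C(=O)CC(C)C)=C1O
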